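The earlier runs and the new flask were computed for an exercise; noise was put on by code.

The eta run, with 1.8 mol% of free catalyst, still held 56.9% of its starting material at 120 s. From that reading we choose the next charge.

| flask | starting material | second substrate | free catalyst | remark | time |
|---|---|---|---|---|---|
| beta | 0.050 M | 1 equiv | 0.32 mol% | run made earlier |  |
| eta | 0.050 M | 1 equiv | 1.8 mol% | run made earlier |  |
| delta | 0.050 M | 1.7 equiv | 1 mol% | run made earlier |  |
| midnight | 0.20 M | 0.500 equiv | 0.25 mol% |  | 2.0 min |
| dawn | 0.050 M | 1.00 equiv | 1 mol% |  | 2.0 min |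
| winter | 0.015 M | 4.00 equiv | 0.25 mol% |  | 2.0 min |
| noon | 0.050 M | 1.00 equiv | 1.5 mol% |  | 2.0 min |
| spring | 0.050 M | 1.00 equiv | 0.6 mol% |  | 2.0 min |

| run | time / s | target / % | starting material / % |
|---|---|---|---|
| beta | 10.0 | 0.3 | 98.7 |
| beta | 15.0 | 1.8 | 98.5 |
| beta | 25.0 | 1.7 | 98.6 |
| beta | 40.0 | 3.4 | 97.6 |
| beta | 80.0 | 6.3 | 94.9 |
| beta | 120 | 9.1 | 91.7 |
| eta | 10.0 | 4.2 | 96.2 |
| eta | 25.0 | 9.4 | 89.5 |
| eta | 40.0 | 15.7 | 83.0 |
| eta | 60.0 | 22.0 | 76.6 |
| eta | 90.0 | 33.4 | 65.8 |
| eta | 120 | 41.9 | 56.9 |
| delta | 10.0 | 2.3 | 97.5 |
| delta | 30.0 | 5.7 | 93.7 |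
| delta | 60.0 | 13.5 | 87.5 |
| delta | 80.0 | 16.6 | 82.4 |
| delta | 120 | 24.2 | 75.9 |

(standard deviation of a reading: 0.5 percentage points)



* all flasks from highest to lowest amount of target, in percent of the starting material charged, at 2.0 min (midnight / dawn / winter / noon / spring)
* the same order at 8.0 min (midnight / dawn / winter / noon / spring)
* the amount of target, in percent of the starting material charged of the flask you put first, at 2.0 min
* the amount of target, in percent of the starting material charged of the flask you put last, at 2.0 min

Eta is the deepest of the runs, ending lower than beta or delta, so scatter weighs least there. We carry the half-life dose, the catalyst concentration multiplied by the half-life of the starting material, which assumes a pseudo-first-order loss at fixed catalyst. Eta gives 0.133 M·s; the last readings of beta and delta give 0.154 M·s and 0.151 M·s. Dividing the dose by a flask's catalyst concentration gives its half-life, and counting half-lives gives the fraction turned into target.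

Noon then has a half-life of 177 s, which gives 37.5% at 2.0 min. Dawn has 266 s, which gives 26.9%. Midnight is charged with the same catalyst concentration as dawn on a quarter of dawn's loading, so our count ties the two. But every run stood at 0.050 M, and midnight stands at 0.20 M. We therefore charge midnight next: a tie in percent of the charge would mean a factor of 4.00 more target per litre from the same catalyst concentration, and a gap would show that the dose does not carry over to midnight's charge, where the concentrations of starting material and second substrate both differ from dawn's.

The forecast, reasoning that “k scales with catalyst concentration”, gives noon > dawn > midnight > spring > winter at 2.0 min and noon > dawn > spring > midnight > winter at 8.0 min. It puts the first flask at 34.5% (32% to 37%), below our noon, and the last at 2.2% (1.5% to 3.5%).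

The flasks give noon > dawn > spring > midnight > winter at 2.0 min and noon > dawn > spring > midnight > winter at 8.0 min, with noon at 36.7% and winter at 2.50% at 2.0 min.

    second substrate + free catalyst ⇌ catalyst intermediate B (K = 6.90 M⁻¹, k = 13.3 M⁻¹ s⁻¹)
    catalyst intermediate A → free catalyst + target (k = 0.903 s⁻¹)
    catalyst intermediate B → free catalyst + second product (k = 0.796 s⁻¹)
    starting material + free catalyst ⇌ catalyst intermediate A (K = 6000 M⁻¹, k = 8.08 M⁻¹ s⁻¹)

The count holds on noon, 37.5% against 36.7%, but midnight parts from it: 14.3% against 26.9%, while dawn gives 25.8%. At 2.00 min, midnight holds 51.3% of its catalyst as catalyst intermediate A, its largest form, and dawn holds 21.5%. The neighbour of winter is charged with 1 mol% of free catalyst, on winter's 0.015 M of starting material and 4.00 equiv of second substrate. Its half-life counts as 885 s, which gives 8.97% target, and the flask gives 9.69%.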